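Numbering: chroman half O1, C2 to C4, C4a to C8a (benzene ring B); chromene half likewise with primes (benzene ring A). Retrosynthetic cuts, in this order: C1–C2 of both prenyl groups (back to methyl esters on C8 and C8'), the ring A pyran (O1'–C2' and C4'–C4a'), C7'–C8' of ring A, C4–C6', then the ring B pyran and C7–C8 of ring B.
Feature used: ring A is a resorcinol with O8a' and O5' in a 1,3 relation, C6' lies between the former C5' and C7' carbonyl carbons and C8' bears one extra carbon. Ring A therefore unfolds to a methyl 3,5,7-trioxo ester whose acyl ketene end is stored as a dioxinone; ring B has the same pattern without the substituent on the carbon that matches C6'.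
Forward: one diketo-dioxinone is used twice. It first folds to the ring B resorcylate, whose chelated oxygen becomes O1 of the pyran (propargyl ether, Claisen rearrangement), and hydration of the chromene gives the chroman-4-ol.
The same diketo-dioxinone then adds through its central carbon (C6') to the ortho-quinone methide of that chromanol (bond C4–C6'), and the chromanyl diketo-dioxinone folds to ring A in the key step.
The ring A pyran is closed as for ring B, both esters are turned together into the two prenyl groups, and four aryl silyl ethers are cleaved last. The C8 ester is kept until then because the hydration that activates C4 would not spare a prenyl alkene.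
Stereochemistry: C4 (R) is the only stereocentre. A chiral phosphoric acid sets it in the quinone methide addition, C6' stops being stereogenic when ring A aromatises, and O5 stays silylated during the fold so that the C4–C6' bond cannot reopen.

Key step: step 11

Abbreviations: TIPS = triisopropylsilyl; Ar = 4-(triisopropylsilyloxy)phenyl; "arm" = the 2-Ar-ethyl group; TRIP = 3,3'-bis(2,4,6-triisopropylphenyl)-1,1'-binaphthyl-2,2'-diyl hydrogen phosphate.
Assumption: the sense of induction of the phosphoric acid on this cyclic quinone methide cannot be predicted with certainty; the route is written with the enantiomer of TRIP that gives 4R, to be identified from the first run. The compounds between the coupling and the fold are mixtures of C6' epimers and enols, so their SMILES leave C6' undefined.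

Step 1
Reactants: 1 3-(4-hydroxyphenyl)propanoic acid
Product: 3 3-[4-(triisopropylsilyloxy)phenyl]propanoic acid, via silyl ester 2 (not isolated)
Conditions: iPr3SiCl (2.2 equiv), imidazole, DMF, rt; then AcOH/THF/H2O (3:1:1), rt
Reagents that add atoms: triisopropylsilyl chloride, CC(C)[Si](Cl)(C(C)C)C(C)C
Why: Silylation of both acidic oxygens followed by selective hydrolysis of the much more labile silyl ester is a standard phenol protection, and the aryl TIPS ether is chosen because it should tolerate the amide bases, carbonate, heat and hydride used later and still fall to fluoride at the end.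

Step 2
Reactants: 4 2,2,6-trimethyl-4H-1,3-dioxin-4-one
Product: 5 2,2-dimethyl-6-(2-oxopropyl)-4H-1,3-dioxin-4-one (keto-dioxinone)
Conditions: 4 (2 equiv), LiN(SiMe3)2 (2 equiv), THF, −78 °C; AcCl (1 equiv), −78 to −20 °C; 1 M HCl
Reagents that add atoms: acetyl chloride, CC(=O)Cl
Why: The lithium dienolate of the dioxinone is acylated on its gamma carbon (vinylogous Claisen condensation), the second equivalent of enolate absorbing the more acidic product.

Step 3
Reactants: 5 keto-dioxinone; 3 3-[4-(triisopropylsilyloxy)phenyl]propanoic acid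
Product: 7 2,2-dimethyl-6-(2,4-dioxo-6-Ar-hexyl)-4H-1,3-dioxin-4-one (diketo-dioxinone), via acyl imidazole 6 (not isolated)
Conditions: 3, 1,1'-carbonyldiimidazole, THF, rt; this solution added to 5 (2 equiv), LiN(iPr)2 (4.1 equiv), THF, −78 to −40 °C; 1 M HCl
Reagents that add atoms: none
Why: The dianion of the keto-dioxinone reacts at its terminal, last-formed carbanion with the acyl imidazole (crossed Claisen condensation of a dianion), which is the established route to diketo-dioxinones, and the excess dianion absorbs the acidic product.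

Step 4
Reactants: 7 diketo-dioxinone; 8 methanol
Product: 11 methyl 2,4-dihydroxy-6-(2-Ar-ethyl)benzoate (ring B resorcylate), via acyl ketene 9 (not isolated), via triketo ester 10 (not isolated)
Conditions: PhMe, MeOH (10 equiv), 110 °C (sealed tube); concentrate; Cs2CO3, THF, rt; then HCl in MeOH, rt
Reagents that add atoms: none
Why: Retro-[4+2] loss of acetone, capture of the ketene by methanol and aldol aromatisation of the triketo ester is the known resorcylate synthesis from diketo-dioxinones, and it rehearses the key step on the unsubstituted chain.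

Step 5
Reactants: 11 ring B resorcylate
Product: 12 methyl 4-(benzyloxy)-2-hydroxy-6-(2-Ar-ethyl)benzoate
Conditions: BnBr (1.05 equiv), K2CO3, acetone, rt
Reagents that add atoms: benzyl bromide, BrCc1ccccc1
Why: Williamson etherification should go to the oxygen para to the ester because the ortho hydroxyl is held in a hydrogen bond to the ester carbonyl, which leaves the chelated oxygen (the future O1) as the only free phenol.

Step 6
Reactants: 12 benzyl ether
Product: 13 methyl 4-(benzyloxy)-2-[(2-methylbut-3-yn-2-yl)oxy]-6-(2-Ar-ethyl)benzoate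
Conditions: HC≡CCMe2Cl (3 equiv), K2CO3, KI, CuI (10 mol %), dry DMF, 60 °C
Reagents that add atoms: 3-chloro-3-methylbut-1-yne, CC(C)(Cl)C#C
Why: Copper-assisted O-alkylation of a phenoxide by the tertiary propargylic chloride is the standard entry to aryl 1,1-dimethylpropargyl ethers and works well with electron-poor phenoxides such as this salicylate once carbonate in DMF has broken the chelate.

Step 7
Reactants: 13 propargyl ether
Product: 14 methyl 5-(benzyloxy)-2,2-dimethyl-7-(2-Ar-ethyl)-2H-chromene-8-carboxylate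
Conditions: 1,2-dichlorobenzene, 170 °C
Reagents that add atoms: none
Why: Aromatic propargyl Claisen rearrangement to the only free ortho carbon (the future C4a), enolisation, 1,5-hydrogen shift and oxa-6π electrocyclisation should give the 2,2-dimethyl-2H-chromene with the pyran fixed on the oxygen next to the ester.

Step 8
Reactants: 14 chromene
Product: 15 methyl 5-(benzyloxy)-4-hydroxy-2,2-dimethyl-7-(2-Ar-ethyl)chromane-8-carboxylate (racemic)
Conditions: Co(acac)2 (20 mol %), PhSiH3, O2 (1 atm), THF, rt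
Reagents that add atoms: dioxygen, O=O
Why: Mukaiyama hydration delivers hydrogen to C3 and oxygen to the benzylic radical at C4, so the chroman-4-ol should form regioselectively, and its configuration is irrelevant because C4 becomes planar in step 10.

Step 9
Reactants: 15 chromanol benzyl ether
Product: 16 methyl 4,5-dihydroxy-2,2-dimethyl-7-(2-Ar-ethyl)chromane-8-carboxylate (racemic)
Conditions: H2 (1 atm), 10% Pd/C, EtOAc, rt
Reagents that add atoms: none
Why: Hydrogenolysis of the aryl benzyl ether frees O5 under neutral conditions that should leave the aryl TIPS ether, the ester and (in ethyl acetate without acid) the benzylic alcohol untouched, and no alkene is present at this stage.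

Step 10
Reactants: 16 ring B chroman-4,5-diol; 7 diketo-dioxinone
Product: 18 O5-TIPS chromanyl diketo-dioxinone (4R; C6' epimers and enols), via phenol adduct 17 (not isolated)
Conditions: TRIP (10 mol %, whichever enantiomer leads to the 4R series), 7 (1.5 equiv), 4 Å molecular sieves, CH2Cl2, 0 °C to rt, 16 added slowly; then 2,6-lutidine, iPr3SiOTf, −78 to 0 °C; AcOH/THF/H2O work-up
Reagents that add atoms: triisopropylsilyl trifluoromethanesulfonate, CC(C)[Si](OS(=O)(=O)C(F)(F)F)(C(C)C)C(C)C
Why: Chiral phosphoric acid-catalysed dehydration of an ortho-hydroxybenzylic alcohol to an ortho-quinone methide and conjugate addition of a 1,3-diketone enol (here through C6') is a known enantioselective reaction type in which the phosphate holds the quinone methide oxygen and the enol in one hydrogen-bonded ion pair and so selects the face of C4 (4R), while silylation of O5 in the same flask stops the phenol from closing onto a ketone and the aqueous acetic acid hydrolyses any enol silyl ether.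

Step 11
Reactants: 18 O5-TIPS chromanyl diketo-dioxinone; 8 methanol
Product: 21 ring A resorcylate (4R) with the methyl ester on C8' and free hydroxyls on C8a' and C5', via acyl ketene 19 (not isolated), via triketo ester 20 (not isolated)
Conditions: PhMe, MeOH (10 equiv), 110 °C (sealed tube); concentrate; Cs2CO3, THF, 0 °C to rt; then HCl in MeOH, rt
Reagents that add atoms: none
Why: Heat opens the dioxinone by retro-[4+2] loss of acetone to acyl ketene 19, which the excess methanol should intercept as triketo ester 20 before the C5' enol oxygen can close a pyranone; carbonate then forms the C8' enolate, which adds to the C7' ketone, and acid completes loss of water and enolisation of the C8a' and C5' carbonyls to the phenols. The closest known reaction type is the thermolysis, alcohol trapping and aldol aromatisation of diketo-dioxinones to resorcylate esters, here with a substituent on the central diketone carbon. Ring A closes by a 6-(enolendo)-exo-trig aldol addition (C8' to the C7' carbonyl), made irreversible by dehydration to the arene. No stereocentre is created that survives, since the aldol carbinol and C6' both end as aromatic carbons; the existing C4 centre is held because O5 is silylated, so that no phenoxide can expel the diketone by retro-Michael cleavage of C4–C6', and C4–H is not acidic. The step needs regioselectivity among aldol, Claisen and lactone closures: C8' is the only carbon activated by two carbonyl groups that can reach a ketone through a six-membered ring (the more acidic C4a' could only form four-membered rings), the arm methylene is singly activated, and Claisen closure from C6' onto the ester would give a quaternary carbon that cannot aromatise and therefore reverts. Running the base stage in THF instead of methanol should keep the aryl silyl ethers, above all the one on O5 that is para to the ring B ester.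

Step 12
Reactants: 21 ring A resorcylate
Product: 22 O5'-TIPS ether of 21 (tetrakis-TIPS; O8a'–H free)
Conditions: iPr3SiCl (1.5 equiv), imidazole, DMAP (cat.), DMF, 40 °C
Reagents that add atoms: triisopropylsilyl chloride, CC(C)[Si](Cl)(C(C)C)C(C)C
Why: Silyl chloride and imidazole should silylate the unchelated O5' only, because O8a' is hydrogen-bonded to the C8' ester, and this leaves O8a' as the single phenol for the pyran annulation.

Step 13
Reactants: 22 tetrakis-TIPS resorcylate
Product: 23 O8a' 2-methylbut-3-yn-2-yl ether of 22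
Conditions: HC≡CCMe2Cl (3 equiv), K2CO3, KI, CuI (10 mol %), dry DMF, 60 °C
Reagents that add atoms: 3-chloro-3-methylbut-1-yne, CC(C)(Cl)C#C
Why: This is the copper-assisted propargylation of step 6 on the same local pattern (a phenoxide ortho to a methyl ester), and dry carbonate should not attack the hindered TIPS ethers.

Step 14
Reactants: 23 propargyl ether
Product: 24 ring A chromene diester (4R)
Conditions: 1,2-dichlorobenzene, 170 °C
Reagents that add atoms: none
Why: The propargyl Claisen rearrangement can only go to C4a' (C8' is blocked by the ester) and the following electrocyclisation closes the 2,2-dimethylpyran on O8a', while C4 is a doubly benzylic CH with no ionising or enolising path under neutral heat.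

Step 15
Reactants: 24 chromene diester
Product: 25 bis(hydroxymethyl) compound (CH2OH on C8 and C8')
Conditions: iBu2AlH (8 equiv), CH2Cl2, −78 to 0 °C; aq. potassium sodium tartrate
Reagents that add atoms: none
Why: Hydride reduction of both hindered aryl methyl esters to the benzylic alcohols is routine, and aryl silyl ethers and the chromene alkene are inert to iBu2AlH.

Step 16
Reactants: 25 diol
Product: 26 bis(bromomethyl) compound (CH2Br on C8 and C8')
Conditions: CBr4, PPh3, CH2Cl2, −20 °C; short plug of basic Al2O3, used at once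
Reagents that add atoms: carbon tetrabromide, BrC(Br)(Br)Br
Why: The Appel reaction converts primary benzylic alcohols into bromides under neutral conditions at low temperature, which suits these electron-rich and therefore labile benzylic halides.

Step 17
Reactants: 26 dibromide
Product: 27 bis-prenyl tetrakis-TIPS ether (4R)
Conditions: Me2C=CHMgBr (6 equiv), CuI (20 mol %), THF, −40 to 0 °C
Reagents that add atoms: (2-methylprop-1-en-1-yl)magnesium bromide, CC(C)=C[Mg]Br
Why: Copper-catalysed coupling of a benzylic bromide with an alkenyl Grignard reagent forms each ArCH2–CH=CMe2 bond and so both prenyl groups in one operation, with the position of the double bond fixed by the reagent.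

Step 18
Reactants: 27 bis-prenyl tetrakis-TIPS ether
Product: 28 CNP0103951.1 (target, 4R)
Conditions: Bu4NF (6 equiv), AcOH (6 equiv), THF, 0 °C to rt
Reagents that add atoms: none
Why: Fluoride cleaves the four aryl silyl ethers, and the acetic acid buffers the phenoxides so that the electron-rich chromene and the C4 benzylic centre should see neither strong base nor acid.

Compound list
1 | 3-(4-hydroxyphenyl)propanoic acid | OC(=O)CCc1ccc(O)cc1 | starting material
2 | triisopropylsilyl 3-[4-(triisopropylsilyloxy)phenyl]propanoate | CC(C)[Si](OC(=O)CCc1ccc(O[Si](C(C)C)(C(C)C)C(C)C)cc1)(C(C)C)C(C)C | intermediate (not isolated)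
3 | 3-[4-(triisopropylsilyloxy)phenyl]propanoic acid | OC(=O)CCc1ccc(O[Si](C(C)C)(C(C)C)C(C)C)cc1 | intermediate
4 | 2,2,6-trimethyl-4H-1,3-dioxin-4-one | CC1=CC(=O)OC(C)(C)O1 | starting material
5 | 2,2-dimethyl-6-(2-oxopropyl)-4H-1,3-dioxin-4-one | CC(=O)CC1=CC(=O)OC(C)(C)O1 | intermediate
6 | 1-{3-[4-(triisopropylsilyloxy)phenyl]propanoyl}imidazole | O=C(CCc1ccc(O[Si](C(C)C)(C(C)C)C(C)C)cc1)n1ccnc1 | intermediate (not isolated)
7 | 2,2-dimethyl-6-{2,4-dioxo-6-[4-(triisopropylsilyloxy)phenyl]hexyl}-4H-1,3-dioxin-4-one (enol tautomers) | CC1(C)OC(=O)C=C(CC(=O)CC(=O)CCc2ccc(O[Si](C(C)C)(C(C)C)C(C)C)cc2)O1 | intermediate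
8 | methanol | CO | starting material
9 | 3,5,7-trioxo-9-[4-(triisopropylsilyloxy)phenyl]non-1-en-1-one (acyl ketene) | O=C=CC(=O)CC(=O)CC(=O)CCc1ccc(O[Si](C(C)C)(C(C)C)C(C)C)cc1 | intermediate (not isolated)
10 | methyl 3,5,7-trioxo-9-[4-(triisopropylsilyloxy)phenyl]nonanoate | COC(=O)CC(=O)CC(=O)CC(=O)CCc1ccc(O[Si](C(C)C)(C(C)C)C(C)C)cc1 | intermediate (not isolated)
11 | methyl 2,4-dihydroxy-6-{2-[4-(triisopropylsilyloxy)phenyl]ethyl}benzoate | COC(=O)c1c(O)cc(O)cc1CCc1ccc(O[Si](C(C)C)(C(C)C)C(C)C)cc1 | intermediate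
12 | methyl 4-(benzyloxy)-2-hydroxy-6-{2-[4-(triisopropylsilyloxy)phenyl]ethyl}benzoate | COC(=O)c1c(O)cc(OCc2ccccc2)cc1CCc1ccc(O[Si](C(C)C)(C(C)C)C(C)C)cc1 | intermediate
13 | methyl 4-(benzyloxy)-2-[(2-methylbut-3-yn-2-yl)oxy]-6-{2-[4-(triisopropylsilyloxy)phenyl]ethyl}benzoate | COC(=O)c1c(OC(C)(C)C#C)cc(OCc2ccccc2)cc1CCc1ccc(O[Si](C(C)C)(C(C)C)C(C)C)cc1 | intermediate
14 | methyl 5-(benzyloxy)-2,2-dimethyl-7-{2-[4-(triisopropylsilyloxy)phenyl]ethyl}-2H-chromene-8-carboxylate | COC(=O)c1c(CCc2ccc(O[Si](C(C)C)(C(C)C)C(C)C)cc2)cc(OCc2ccccc2)c2C=CC(C)(C)Oc12 | intermediate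
15 | methyl 5-(benzyloxy)-4-hydroxy-2,2-dimethyl-7-{2-[4-(triisopropylsilyloxy)phenyl]ethyl}chromane-8-carboxylate (racemic) | COC(=O)c1c(CCc2ccc(O[Si](C(C)C)(C(C)C)C(C)C)cc2)cc(OCc2ccccc2)c2C(O)CC(C)(C)Oc12 | intermediate
16 | methyl 4,5-dihydroxy-2,2-dimethyl-7-{2-[4-(triisopropylsilyloxy)phenyl]ethyl}chromane-8-carboxylate (racemic) | COC(=O)c1c(CCc2ccc(O[Si](C(C)C)(C(C)C)C(C)C)cc2)cc(O)c2C(O)CC(C)(C)Oc12 | intermediate
17 | methyl (4R)-4-{1-(2,2-dimethyl-4-oxo-4H-1,3-dioxin-6-yl)-2,4-dioxo-6-[4-(triisopropylsilyloxy)phenyl]hexan-3-yl}-5-hydroxy-2,2-dimethyl-7-{2-[4-(triisopropylsilyloxy)phenyl]ethyl}chromane-8-carboxylate (C6' epimers and enols) | CC1(C)OC(=O)C=C(CC(=O)C(C(=O)CCc2ccc(O[Si](C(C)C)(C(C)C)C(C)C)cc2)[C@H]2CC(C)(C)Oc3c(C(=O)OC)c(CCc4ccc(O[Si](C(C)C)(C(C)C)C(C)C)cc4)cc(O)c32)O1 | intermediate (not isolated)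
18 | the 5-(triisopropylsilyloxy) ether of 17, 4R (key-step precursor; C6' epimers and enols) | CC1(C)OC(=O)C=C(CC(=O)C(C(=O)CCc2ccc(O[Si](C(C)C)(C(C)C)C(C)C)cc2)[C@H]2CC(C)(C)Oc3c(C(=O)OC)c(CCc4ccc(O[Si](C(C)C)(C(C)C)C(C)C)cc4)cc(O[Si](C(C)C)(C(C)C)C(C)C)c32)O1 | intermediate
19 | methyl (4R)-2,2-dimethyl-4-{3,5,7,9-tetraoxo-1-[4-(triisopropylsilyloxy)phenyl]non-8-en-4-yl}-5-(triisopropylsilyloxy)-7-{2-[4-(triisopropylsilyloxy)phenyl]ethyl}chromane-8-carboxylate (acyl ketene) | O=C=CC(=O)CC(=O)C(C(=O)CCc1ccc(O[Si](C(C)C)(C(C)C)C(C)C)cc1)[C@H]1CC(C)(C)Oc2c(C(=O)OC)c(CCc3ccc(O[Si](C(C)C)(C(C)C)C(C)C)cc3)cc(O[Si](C(C)C)(C(C)C)C(C)C)c21 | intermediate (not isolated)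
20 | methyl (4R)-4-{9-methoxy-3,5,7,9-tetraoxo-1-[4-(triisopropylsilyloxy)phenyl]nonan-4-yl}-2,2-dimethyl-5-(triisopropylsilyloxy)-7-{2-[4-(triisopropylsilyloxy)phenyl]ethyl}chromane-8-carboxylate (triketo ester) | COC(=O)CC(=O)CC(=O)C(C(=O)CCc1ccc(O[Si](C(C)C)(C(C)C)C(C)C)cc1)[C@H]1CC(C)(C)Oc2c(C(=O)OC)c(CCc3ccc(O[Si](C(C)C)(C(C)C)C(C)C)cc3)cc(O[Si](C(C)C)(C(C)C)C(C)C)c21 | intermediate (not isolated)
21 | methyl (4R)-4-[2,4-dihydroxy-5-(methoxycarbonyl)-6-{2-[4-(triisopropylsilyloxy)phenyl]ethyl}phenyl]-2,2-dimethyl-5-(triisopropylsilyloxy)-7-{2-[4-(triisopropylsilyloxy)phenyl]ethyl}chromane-8-carboxylate (key-step product) | COC(=O)c1c(O)cc(O)c([C@H]2CC(C)(C)Oc3c(C(=O)OC)c(CCc4ccc(O[Si](C(C)C)(C(C)C)C(C)C)cc4)cc(O[Si](C(C)C)(C(C)C)C(C)C)c32)c1CCc1ccc(O[Si](C(C)C)(C(C)C)C(C)C)cc1 | intermediate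
22 | methyl (4R)-4-[4-hydroxy-5-(methoxycarbonyl)-2-(triisopropylsilyloxy)-6-{2-[4-(triisopropylsilyloxy)phenyl]ethyl}phenyl]-2,2-dimethyl-5-(triisopropylsilyloxy)-7-{2-[4-(triisopropylsilyloxy)phenyl]ethyl}chromane-8-carboxylate | COC(=O)c1c(O)cc(O[Si](C(C)C)(C(C)C)C(C)C)c([C@H]2CC(C)(C)Oc3c(C(=O)OC)c(CCc4ccc(O[Si](C(C)C)(C(C)C)C(C)C)cc4)cc(O[Si](C(C)C)(C(C)C)C(C)C)c32)c1CCc1ccc(O[Si](C(C)C)(C(C)C)C(C)C)cc1 | intermediate
23 | the 4-[(2-methylbut-3-yn-2-yl)oxy] ether of 22 (ether on O8a'), 4R | COC(=O)c1c(OC(C)(C)C#C)cc(O[Si](C(C)C)(C(C)C)C(C)C)c([C@H]2CC(C)(C)Oc3c(C(=O)OC)c(CCc4ccc(O[Si](C(C)C)(C(C)C)C(C)C)cc4)cc(O[Si](C(C)C)(C(C)C)C(C)C)c32)c1CCc1ccc(O[Si](C(C)C)(C(C)C)C(C)C)cc1 | intermediate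
24 | methyl (4R)-4-[8-(methoxycarbonyl)-2,2-dimethyl-5-(triisopropylsilyloxy)-7-{2-[4-(triisopropylsilyloxy)phenyl]ethyl}-2H-chromen-6-yl]-2,2-dimethyl-5-(triisopropylsilyloxy)-7-{2-[4-(triisopropylsilyloxy)phenyl]ethyl}chromane-8-carboxylate | COC(=O)c1c(CCc2ccc(O[Si](C(C)C)(C(C)C)C(C)C)cc2)c([C@H]2CC(C)(C)Oc3c(C(=O)OC)c(CCc4ccc(O[Si](C(C)C)(C(C)C)C(C)C)cc4)cc(O[Si](C(C)C)(C(C)C)C(C)C)c32)c(O[Si](C(C)C)(C(C)C)C(C)C)c2c1OC(C)(C)C=C2 | intermediate
25 | the 8,8'-bis(hydroxymethyl) analogue of 24 (both CO2Me reduced to CH2OH), 4R | OCc1c(CCc2ccc(O[Si](C(C)C)(C(C)C)C(C)C)cc2)c([C@H]2CC(C)(C)Oc3c(CO)c(CCc4ccc(O[Si](C(C)C)(C(C)C)C(C)C)cc4)cc(O[Si](C(C)C)(C(C)C)C(C)C)c32)c(O[Si](C(C)C)(C(C)C)C(C)C)c2c1OC(C)(C)C=C2 | intermediate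
26 | the 8,8'-bis(bromomethyl) analogue of 25, 4R | BrCc1c(CCc2ccc(O[Si](C(C)C)(C(C)C)C(C)C)cc2)c([C@H]2CC(C)(C)Oc3c(CBr)c(CCc4ccc(O[Si](C(C)C)(C(C)C)C(C)C)cc4)cc(O[Si](C(C)C)(C(C)C)C(C)C)c32)c(O[Si](C(C)C)(C(C)C)C(C)C)c2c1OC(C)(C)C=C2 | intermediate
27 | (4R)-2,2-dimethyl-4-[2,2-dimethyl-8-(3-methylbut-2-en-1-yl)-5-(triisopropylsilyloxy)-7-{2-[4-(triisopropylsilyloxy)phenyl]ethyl}-2H-chromen-6-yl]-8-(3-methylbut-2-en-1-yl)-5-(triisopropylsilyloxy)-7-{2-[4-(triisopropylsilyloxy)phenyl]ethyl}chromane | CC(C)=CCc1c(CCc2ccc(O[Si](C(C)C)(C(C)C)C(C)C)cc2)c([C@H]2CC(C)(C)Oc3c(CC=C(C)C)c(CCc4ccc(O[Si](C(C)C)(C(C)C)C(C)C)cc4)cc(O[Si](C(C)C)(C(C)C)C(C)C)c32)c(O[Si](C(C)C)(C(C)C)C(C)C)c2c1OC(C)(C)C=C2 | intermediate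
28 | CNP0103951.1: (4R)-4-{5-hydroxy-7-[2-(4-hydroxyphenyl)ethyl]-2,2-dimethyl-8-(3-methylbut-2-en-1-yl)-2H-chromen-6-yl}-7-[2-(4-hydroxyphenyl)ethyl]-2,2-dimethyl-8-(3-methylbut-2-en-1-yl)chroman-5-ol | CC(C)=CCc1c(CCc2ccc(O)cc2)c([C@H]2CC(C)(C)Oc3c(CC=C(C)C)c(CCc4ccc(O)cc4)cc(O)c32)c(O)c2c1OC(C)(C)C=C2 | target

Total step count: 18. Longest linear sequence: 17 steps (step 1 or step 2, then steps 3 to 18).

Steps most likely to fail

Step 10. The quinone methide may lose a C3 proton and drain into the 2H-chromene faster than the diketone enol adds. The phosphate may also discriminate poorly between the faces of a quinone methide that carries no aryl group at C4, or the free phenol of the adduct may close onto a ketone and lose water before it is silylated. Fallback: give up catalytic control and make the bond from the benzyl ether 15 instead of the phenol 16. Brønsted acid-catalysed benzylation of the 1,3-diketone 7 by the secondary benzylic alcohol 15 (TsOH·H2O, 5 mol %, CH2Cl2, rt) should give the racemic O5-benzyl precursor F1. In this reaction the cation stabilised by O1 and O5 is captured at C6', any chromene re-enters by protonation, and no phenol is present. The conditions of step 11 would take F1 through the racemic acyl ketene F2 and the racemic triketo ester F3 to the racemic O5-benzyl resorcylate F4, in which C4 is the only stereocentre. Preparative chromatography on a chiral stationary phase (amylose tris(3,5-dimethylphenylcarbamate)) would give the 4R O5-benzyl resorcylate F5. Hydrogenolysis (H2, 10% Pd/C, EtOAc; no alkene is present yet) would free O5 to give the 4R triphenol F6, and silylation of both unchelated phenols under the conditions of step 12 (iPr3SiCl, 3 equiv) returns to the route at 22.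

Step 11. The aldol closure at the C7' carbonyl, which sits next to the chromanyl-bearing C6', may be slow. At 110 °C the acyl ketene could then be lost to O-acylation by the C5' enol (pyranone), or the open triketo ester could degrade before it cyclises. Fallback: close ring A on the intact dioxinone and make the ester afterwards. From 18, Et3N in CH2Cl2 at rt (aldol addition of the dioxinone dienolate through C8' to the C7' ketone) and then CF3CO2H (dehydration) should give the benzodioxinone F7, the acetonide of the ring A salicylate. This is a known alternative aromatisation of diketo-dioxinones in which no ketene is ever free. Opening of the acetonide with NaOMe in MeOH/THF at 0 °C (transesterification with loss of acetone) would give the methyl ester 21.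

Step 16. The two benzylic bromides, each para to a silyloxy group and ortho to a ring oxygen, may ionise during their formation or on the alumina plug and be lost to solvolysis or self-alkylation. Fallback: avoid the halide. From diol 25, methyl chloroformate and pyridine (CH2Cl2, 0 °C) should give the bis(methyl carbonate) F8, which is stable to chromatography. Palladium-catalysed benzylic Suzuki–Miyaura coupling with 2-methylprop-1-enylboronic acid pinacol ester ([Pd(η3-C3H5)Cl]2, 1,5-bis(diphenylphosphino)pentane, DMF, 80 °C) would then give 27 directly. In that coupling the benzylic carbonate adds oxidatively to zerovalent palladium with loss of CO2, and the methoxide set free activates the boronate.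

Further compounds
F1 | step 10 | racemic O5-benzyl precursor: methyl 5-(benzyloxy)-4-{1-(2,2-dimethyl-4-oxo-4H-1,3-dioxin-6-yl)-2,4-dioxo-6-[4-(triisopropylsilyloxy)phenyl]hexan-3-yl}-2,2-dimethyl-7-{2-[4-(triisopropylsilyloxy)phenyl]ethyl}chromane-8-carboxylate | CC1(C)OC(=O)C=C(CC(=O)C(C(=O)CCc2ccc(O[Si](C(C)C)(C(C)C)C(C)C)cc2)C2CC(C)(C)Oc3c(C(=O)OC)c(CCc4ccc(O[Si](C(C)C)(C(C)C)C(C)C)cc4)cc(OCc4ccccc4)c32)O1
F2 | step 10 | racemic acyl ketene from F1 | O=C=CC(=O)CC(=O)C(C(=O)CCc1ccc(O[Si](C(C)C)(C(C)C)C(C)C)cc1)C1CC(C)(C)Oc2c(C(=O)OC)c(CCc3ccc(O[Si](C(C)C)(C(C)C)C(C)C)cc3)cc(OCc3ccccc3)c21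
F3 | step 10 | racemic triketo ester from F2 | COC(=O)CC(=O)CC(=O)C(C(=O)CCc1ccc(O[Si](C(C)C)(C(C)C)C(C)C)cc1)C1CC(C)(C)Oc2c(C(=O)OC)c(CCc3ccc(O[Si](C(C)C)(C(C)C)C(C)C)cc3)cc(OCc3ccccc3)c21
F4 | step 10 | racemic O5-benzyl resorcylate: methyl 5-(benzyloxy)-4-[2,4-dihydroxy-5-(methoxycarbonyl)-6-{2-[4-(triisopropylsilyloxy)phenyl]ethyl}phenyl]-2,2-dimethyl-7-{2-[4-(triisopropylsilyloxy)phenyl]ethyl}chromane-8-carboxylate | COC(=O)c1c(O)cc(O)c(C2CC(C)(C)Oc3c(C(=O)OC)c(CCc4ccc(O[Si](C(C)C)(C(C)C)C(C)C)cc4)cc(OCc4ccccc4)c32)c1CCc1ccc(O[Si](C(C)C)(C(C)C)C(C)C)cc1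
F5 | step 10 | 4R O5-benzyl resorcylate (resolved F4) | COC(=O)c1c(O)cc(O)c([C@H]2CC(C)(C)Oc3c(C(=O)OC)c(CCc4ccc(O[Si](C(C)C)(C(C)C)C(C)C)cc4)cc(OCc4ccccc4)c32)c1CCc1ccc(O[Si](C(C)C)(C(C)C)C(C)C)cc1
F6 | step 10 | 4R triphenol: methyl (4R)-4-[2,4-dihydroxy-5-(methoxycarbonyl)-6-{2-[4-(triisopropylsilyloxy)phenyl]ethyl}phenyl]-5-hydroxy-2,2-dimethyl-7-{2-[4-(triisopropylsilyloxy)phenyl]ethyl}chromane-8-carboxylate | COC(=O)c1c(O)cc(O)c([C@H]2CC(C)(C)Oc3c(C(=O)OC)c(CCc4ccc(O[Si](C(C)C)(C(C)C)C(C)C)cc4)cc(O)c32)c1CCc1ccc(O[Si](C(C)C)(C(C)C)C(C)C)cc1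
F7 | step 11 | benzodioxinone: methyl (4R)-4-[7-hydroxy-2,2-dimethyl-4-oxo-5-{2-[4-(triisopropylsilyloxy)phenyl]ethyl}-4H-1,3-benzodioxin-6-yl]-2,2-dimethyl-5-(triisopropylsilyloxy)-7-{2-[4-(triisopropylsilyloxy)phenyl]ethyl}chromane-8-carboxylate | CC1(C)OC(=O)c2c(O1)cc(O)c([C@H]3CC(C)(C)Oc4c(C(=O)OC)c(CCc5ccc(O[Si](C(C)C)(C(C)C)C(C)C)cc5)cc(O[Si](C(C)C)(C(C)C)C(C)C)c43)c2CCc1ccc(O[Si](C(C)C)(C(C)C)C(C)C)cc1
F8 | step 16 | bis(methyl carbonate) of diol 25 | COC(=O)OCc1c(CCc2ccc(O[Si](C(C)C)(C(C)C)C(C)C)cc2)c([C@H]2CC(C)(C)Oc3c(COC(=O)OC)c(CCc4ccc(O[Si](C(C)C)(C(C)C)C(C)C)cc4)cc(O[Si](C(C)C)(C(C)C)C(C)C)c32)c(O[Si](C(C)C)(C(C)C)C(C)C)c2c1OC(C)(C)C=C2
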